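A direct plan would make a two-ring iodo aldehyde A1 holding rings C and D by SNAr on 4-fluoro-2,6-dimethoxybenzaldehyde, join it four times to a growing phenol, at first the two-ring phenol A2, by copper-catalysed etherification, turn each terminal CHO into the next OH by peracid oxidation, and finally strip 25 methyl groups from the ten-ring ether A3 with BBr3.
Its weakest steps would be:
(1) the fourfold CuI-catalysed etherification of a 2,6-dimethoxyphenol with an electron-rich, ortho-aryloxy aryl iodide: a tri-ortho-substituted ether, slow oxidative addition, hydrodeiodination as competitor, on ever larger material;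
(2) the four aldehyde-to-phenol oxidations: half of the linear steps would only exchange CHO for OH, while a peracid would meet up to ten oxidisable polyalkoxyarene rings and each product would be an air-sensitive 2,6-dimethoxy-4-aryloxyphenol;
(3) the last step, 25 ether cleavages by BBr3 on the most precious material, where every incomplete cleavage would leave an inseparable partial ether of a 26-fold phenol.
No stereocentre or ring closure would be left to chance, since the target has neither.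

**Plan of the new route**

Every ring from B to J carries three neighbouring oxygens at C-3, C-4 and C-5 and its chain ether oxygen at C-1, meta to C-3 and C-5. In rings B, D, F, H and J both neighbours of C-1 carry H; in rings C, E, G and I the neighbour C-6, beside the C-5 oxygen, carries the next ether oxygen.
This is what a 3,4,5-trioxygenated benzyne takes up: the nucleophile at the aryne carbon remote from the flanking oxygen, a second group at the carbon next to it. All nine O–C-1 bonds are therefore cut at aryne carbons.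
The bond from the C-4 oxygen of ring B to C-1 of ring C and the C-6–O bond of ring C are made together in one three-component aryne step, run once on a ring-pair block 19 (rings B and C) that is used four times. The other five bonds come from fluoride-triggered addition of a phenol O–H across the aryne of 19 or of 13.
Rings are joined in the order A, (B+C), (D+E), (F+G), (H+I), J, with all 26 oxygens as benzyl ethers from two commercial arenes.
No copper coupling remains (arynes accept di-ortho-substituted phenols at room temperature), no aldehyde or peracid (the oxygens come from quinone 6 and the key step), and no demethylation (neutral hydrogenolysis).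

Key step: step 8

Assumption: 1,3,5-tris(benzyloxy)benzene and 3,5-bis(benzyloxy)phenol are taken as commercial; the target is achiral, so no stereocentre has to be set.

**Route**

Step 1
Reactants: 1 1,3,5-tris(benzyloxy)benzene
Product: 2 2-bromo-1,3,5-tris(benzyloxy)benzene
Conditions: NBS (1.0 equiv), CH2Cl2, −40 °C to 0 °C, dark
Reagents that add atoms: N-bromosuccinimide, O=C1CCC(=O)N1Br
Why: Electrophilic aromatic bromination of the phloroglucinol triether, whose three ring positions are equivalent, should stop at the monobromide with one equivalent of NBS and leave the unactivated benzyl rings alone.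

Step 2
Reactants: 2 2-bromo-1,3,5-tris(benzyloxy)benzene
Product: 4 2,4,6-tris(benzyloxy)phenol (ring A phenol), via dimethyl arylboronate 3 (not isolated)
Conditions: n-BuLi (1.05 equiv), THF, −78 °C; B(OMe)3, −78 °C to 0 °C; then 30% H2O2, aq. NaHCO3, 0 °C; under argon
Reagents that add atoms: hydrogen peroxide, OO
Why: Bromine–lithium exchange at −78 °C (faster than benzylic deprotonation), borylation and boronate oxidation (1,2-aryl shift from boron to oxygen) should give the phenol.

Step 3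
Reactants: 5 3,5-bis(benzyloxy)phenol
Product: 6 2,6-bis(benzyloxy)-1,4-benzoquinone
Conditions: (KSO3)2NO (2.5 equiv), KH2PO4 buffer, Bu4NHSO4 (cat.), CH2Cl2/H2O, rt
Reagents that add atoms: potassium nitrosodisulfonate, [K+].[K+].[O]N(S(=O)(=O)[O-])S(=O)(=O)[O-]
Why: Teuber oxidation: two equivalents of the nitrosodisulfonate radical should oxidise the phenol at its free para position, between the two benzyloxy groups, and so place the fourth oxygen of ring B.

Step 4
Reactants: 6 2,6-bis(benzyloxy)-1,4-benzoquinone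
Product: 8 2,6-bis(benzyloxy)-3-bromobenzene-1,4-diol, via bromoquinone 7 (not isolated)
Conditions: Br2 (1.0 equiv), NaOAc, AcOH/CH2Cl2, 0 °C to rt; then Na2S2O4, H2O/EtOAc, rt
Reagents that add atoms: bromine, BrBr
Why: Electrophilic bromination of the enol-ether double bond of the alkoxyquinone (addition–elimination; C-3 and C-5 are equivalent), then dithionite reduction, should give the hydroquinone with bromine next to the unhindered hydroxyl.

Step 5
Reactants: 8 2,6-bis(benzyloxy)-3-bromobenzene-1,4-diol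
Product: 12 3,5-bis(benzyloxy)-4-hydroxy-2-(trimethylsilyl)phenyl trifluoromethanesulfonate (ring B aryne precursor; free 4-OH), via bis-silyl ether 9 (not isolated), via lithium 2-silylphenoxide 10 (not isolated), via O-silyl triflate 11 (not isolated)
Conditions: (Me3Si)2NH, THF, 65 °C, then evaporation; n-BuLi (1.05 equiv), THF, −78 °C; Tf2O (1.1 equiv), −78 °C to 0 °C; then citric acid, MeOH/H2O, rt
Reagents that add atoms: hexamethyldisilazane, C[Si](C)(C)N[Si](C)(C)C; trifluoromethanesulfonic anhydride, O=S(=O)(OS(=O)(=O)C(F)(F)F)C(F)(F)F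
Why: This is the standard route to a 2-(trimethylsilyl)aryl triflate (O-silylation, bromine–lithium exchange, retro-Brook O-to-C silyl shift from the neighbouring oxygen only, triflation of the phenoxide so released); the silyl ether on the hindered oxygen acts as a temporary protecting group and is hydrolysed on work-up.

Step 6
Reactants: 12 ring B aryne precursor with free 4-OH
Product: 13 3,4,5-tris(benzyloxy)-2-(trimethylsilyl)phenyl trifluoromethanesulfonate (ring J aryne precursor)
Conditions: BnBr (1.5 equiv), K2CO3, acetone, 50 °C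
Reagents that add atoms: benzyl bromide, BrCc1ccccc1
Why: Williamson O-benzylation of the hindered phenol under carbonate conditions should leave the silyl triflate, which needs fluoride to react, intact.

Step 7
Reactants: 13 ring J aryne precursor
Product: 14 3,4,5-tris(benzyloxy)-2-iodophenyl trifluoromethanesulfonate
Conditions: ICl (1.05 equiv), CH2Cl2, −78 °C to 0 °C
Reagents that add atoms: iodine monochloride, ICl
Why: ipso-Iododesilylation (electrophilic substitution at the silicon-bearing carbon, activated by the ortho and para benzyloxy groups and faster than C–H iodination) should exchange SiMe3 for iodine and give a fluoride-free trigger for the same aryne.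

Step 8
Reactants: 12 ring B aryne precursor with free 4-OH; 14 3,4,5-tris(benzyloxy)-2-iodophenyl trifluoromethanesulfonate
Product: 18 3,5-bis(benzyloxy)-4-[3,4,5-tris(benzyloxy)-2-hydroxyphenoxy]-2-(trimethylsilyl)phenyl trifluoromethanesulfonate (ring-pair phenol B–C), via aryne 15 (not isolated), via arylmagnesium chloride 16 (not isolated), via dimethyl arylboronate 17 (not isolated)
Conditions: 12, Me3SiCH2MgCl (1.0 equiv), THF, −78 °C; 14 (1.3 equiv), then Me3SiCH2MgCl (1.4 equiv) slowly, −78 °C to −30 °C; B(OMe)3 (4 equiv), −78 °C to rt; then 30% H2O2, aq. NaHCO3, 0 °C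
Reagents that add atoms: hydrogen peroxide, OO
Why: Proposed new method: iodine–magnesium exchange on 14 and loss of MgCl(OTf) should give aryne 15, whose triple bond lies between C-1 (next to the ring H) and C-6 (next to the C-5 benzyloxy group); the inductively withdrawing C-5 oxygen makes C-1 the electrophilic end, so the chloromagnesium phenoxide of 12 should add at C-1 and leave the carbanion at C-6, held as arylmagnesium 16 between two oxygen donors. Borylation of 16 and oxidative boron-to-oxygen aryl shift (retention at carbon) should then deliver the C-6 hydroxyl, so that ring C takes up its two neighbouring oxygens in one operation. The closest known reaction type is the addition of magnesium thiolates and amides to arynes generated from 2-magnesiated aryl sulfonates with electrophilic capture of the new arylmagnesium, together with the fluoride-mediated O-arylation of phenols by arynes; no ring is closed and no stereocentre is formed. The step needs regioselectivity (secured by the single flanking benzyloxy group of 15), O- rather than C-attack of the phenoxide (both ortho positions and the para position of 12 are substituted) and survival of the silyl triflate of 12 (inert without fluoride or a catalyst; Me3SiCH2MgCl is a poor arynophile).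

Step 9
Reactants: 18 ring-pair phenol B–C
Product: 19 3,5-bis(benzyloxy)-4-[3,4,5-tris(benzyloxy)-2-(methoxymethoxy)phenoxy]-2-(trimethylsilyl)phenyl trifluoromethanesulfonate (ring-pair aryne precursor B–C)
Conditions: MOMCl (3 equiv), iPr2NEt (4 equiv), CH2Cl2, 0 °C to 40 °C
Reagents that add atoms: chloromethyl methyl ether, COCCl
Why: O-alkylation to the MOM acetal caps the new phenol so that 19 cannot add to its own aryne; MOM is inert to fluoride and leaves under mild acid.

Step 10
Reactants: 4 ring A phenol; 19 ring-pair aryne precursor B–C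
Product: 22 three-ring phenol A–C (8 OBn; OH on C-6 of ring C), via aryne 20 (not isolated), via three-ring MOM ether 21 (not isolated)
Conditions: 19 (1.3 equiv), CsF (4 equiv), MeCN/toluene 1:1, rt to 40 °C, under argon; then HCl (3 M in MeOH), THF, 40 °C
Reagents that add atoms: none
Why: Fluoride-triggered 1,2-elimination gives aryne 20, whose triple bond C-1≡C-2 is flanked only by the C-3 benzyloxy group, so the phenoxide of 4 should add at C-1 and the proton at C-2 (aryne O-arylation of a phenol, tolerant of two ortho substituents); acid methanolysis then removes the MOM group.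

Step 11
Reactants: 22 three-ring phenol A–C; 19 ring-pair aryne precursor B–C
Product: 24 five-ring phenol A–E (13 OBn; OH on C-6 of ring E), via five-ring MOM ether 23 (not isolated)
Conditions: 19 (1.3 equiv), CsF (4 equiv), MeCN/toluene 1:1, rt to 40 °C, under argon; then HCl (3 M in MeOH), THF, 40 °C
Reagents that add atoms: none
Why: The same aryne O-arylation as in step 10, in which fluoride again releases aryne 20 from 19, followed by MOM methanolysis; the reacting phenol has both ortho positions and the para position blocked, so only O-attack at C-1 of the aryne is possible.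

Step 12
Reactants: 24 five-ring phenol A–E; 19 ring-pair aryne precursor B–C
Product: 26 seven-ring phenol A–G (18 OBn; OH on C-6 of ring G), via seven-ring MOM ether 25 (not isolated)
Conditions: 19 (1.5 equiv), CsF (5 equiv), MeCN/toluene 1:1, 40 °C, under argon; then HCl (3 M in MeOH), THF, 40 °C
Reagents that add atoms: none
Why: Third aryne O-arylation through aryne 20, released from 19 as in step 10, followed by MOM methanolysis; the local environment of the reacting hydroxyl is the same as in step 11.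

Step 13
Reactants: 26 seven-ring phenol A–G; 19 ring-pair aryne precursor B–C
Product: 28 nine-ring phenol A–I (23 OBn; OH on C-6 of ring I), via nine-ring MOM ether 27 (not isolated)
Conditions: 19 (1.5 equiv), CsF (5 equiv), MeCN/toluene 1:1, 40 °C, under argon; then HCl (3 M in MeOH), THF, 40 °C
Reagents that add atoms: none
Why: Fourth aryne O-arylation through aryne 20, released from 19 as in step 10, followed by MOM methanolysis, which adds rings H and I.

Step 14
Reactants: 28 nine-ring phenol A–I; 13 ring J aryne precursor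
Product: 29 ten-ring hexacosa-O-benzyl ether A–J
Conditions: 13 (1.5 equiv), CsF (5 equiv), MeCN/toluene 1:1, 40 °C, under argon
Reagents that add atoms: none
Why: Aryne O-arylation of the phenol: fluoride releases from 13 the 3,4,5-tris(benzyloxy)benzyne 15 already met in step 8, and the phenoxide should add at the carbon remote from the flanking benzyloxy group, which gives ring J with its 3,4,5-oxygens and free C-2 and C-6.

Step 15
Reactants: 29 ten-ring hexacosa-O-benzyl ether A–J
Product: 30 CNP0255890.0 (ten-ring chain A–J, 26 free OH; achiral)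
Conditions: H2 (4 bar), Pd(OH)2/C (20 wt %), THF/MeOH 1:1 (degassed), rt; filtration and evaporation under argon
Reagents that add atoms: none
Why: Hydrogenolysis of all 26 benzyl ethers under neutral conditions should release the polyphenol with toluene as the only by-product; diaryl ethers are inert and no stereocentre exists.

**Compound list**

1 | 1,3,5-tris(benzyloxy)benzene | c1c(OCc2ccccc2)cc(OCc2ccccc2)cc1OCc1ccccc1 | starting material
2 | 2-bromo-1,3,5-tris(benzyloxy)benzene | Brc1c(OCc2ccccc2)cc(OCc2ccccc2)cc1OCc1ccccc1 | intermediate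
3 | dimethyl [2,4,6-tris(benzyloxy)phenyl]boronate | COB(OC)c1c(OCc2ccccc2)cc(OCc2ccccc2)cc1OCc1ccccc1 | intermediate
4 | 2,4,6-tris(benzyloxy)phenol (ring A phenol) | Oc1c(OCc2ccccc2)cc(OCc2ccccc2)cc1OCc1ccccc1 | intermediate
5 | 3,5-bis(benzyloxy)phenol | Oc1cc(OCc2ccccc2)cc(OCc2ccccc2)c1 | starting material
6 | 2,6-bis(benzyloxy)-1,4-benzoquinone | O=C1C=C(OCc2ccccc2)C(=O)C(OCc2ccccc2)=C1 | intermediate
7 | 2,6-bis(benzyloxy)-3-bromo-1,4-benzoquinone | O=C1C=C(OCc2ccccc2)C(=O)C(OCc2ccccc2)=C1Br | intermediate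
8 | 2,6-bis(benzyloxy)-3-bromobenzene-1,4-diol | Oc1cc(OCc2ccccc2)c(O)c(OCc2ccccc2)c1Br | intermediate
9 | 1,4-bis(trimethylsilyl) ether of 8 | C[Si](C)(C)Oc1cc(OCc2ccccc2)c(O[Si](C)(C)C)c(OCc2ccccc2)c1Br | intermediate
10 | lithium 3,5-bis(benzyloxy)-2-(trimethylsilyl)-4-(trimethylsilyloxy)phenoxide | [Li+].[O-]c1cc(OCc2ccccc2)c(O[Si](C)(C)C)c(OCc2ccccc2)c1[Si](C)(C)C | intermediate
11 | 3,5-bis(benzyloxy)-2-(trimethylsilyl)-4-(trimethylsilyloxy)phenyl trifluoromethanesulfonate | FC(F)(F)S(=O)(=O)Oc1cc(OCc2ccccc2)c(O[Si](C)(C)C)c(OCc2ccccc2)c1[Si](C)(C)C | intermediate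
12 | 3,5-bis(benzyloxy)-4-hydroxy-2-(trimethylsilyl)phenyl trifluoromethanesulfonate (ring B aryne precursor; free 4-OH) | FC(F)(F)S(=O)(=O)Oc1cc(OCc2ccccc2)c(O)c(OCc2ccccc2)c1[Si](C)(C)C | intermediate
13 | 3,4,5-tris(benzyloxy)-2-(trimethylsilyl)phenyl trifluoromethanesulfonate (ring J aryne precursor) | FC(F)(F)S(=O)(=O)Oc1cc(OCc2ccccc2)c(OCc2ccccc2)c(OCc2ccccc2)c1[Si](C)(C)C | intermediate
14 | 3,4,5-tris(benzyloxy)-2-iodophenyl trifluoromethanesulfonate | FC(F)(F)S(=O)(=O)Oc1cc(OCc2ccccc2)c(OCc2ccccc2)c(OCc2ccccc2)c1I | intermediate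
15 | 3,4,5-tris(benzyloxy)benzyne (1,2-didehydro-3,4,5-tris(benzyloxy)benzene) | C1#CC(OCc2ccccc2)=C(OCc2ccccc2)C(OCc2ccccc2)=C1 | intermediate
16 | {2-[2,6-bis(benzyloxy)-4-(trifluoromethanesulfonyloxy)-3-(trimethylsilyl)phenoxy]-4,5,6-tris(benzyloxy)phenyl}magnesium chloride | FC(F)(F)S(=O)(=O)Oc1cc(OCc7ccccc7)c(Oc2cc(OCc7ccccc7)c(OCc7ccccc7)c(OCc7ccccc7)c2[Mg]Cl)c(OCc7ccccc7)c1[Si](C)(C)C | intermediate
17 | dimethyl boronate corresponding to 16 (B(OMe)2 on C-6 of ring C) | FC(F)(F)S(=O)(=O)Oc1cc(OCc7ccccc7)c(Oc2cc(OCc7ccccc7)c(OCc7ccccc7)c(OCc7ccccc7)c2B(OC)OC)c(OCc7ccccc7)c1[Si](C)(C)C | intermediate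
18 | 3,5-bis(benzyloxy)-4-[3,4,5-tris(benzyloxy)-2-hydroxyphenoxy]-2-(trimethylsilyl)phenyl trifluoromethanesulfonate (ring-pair phenol B–C) | FC(F)(F)S(=O)(=O)Oc1cc(OCc7ccccc7)c(Oc2cc(OCc7ccccc7)c(OCc7ccccc7)c(OCc7ccccc7)c2O)c(OCc7ccccc7)c1[Si](C)(C)C | intermediate
19 | 3,5-bis(benzyloxy)-4-[3,4,5-tris(benzyloxy)-2-(methoxymethoxy)phenoxy]-2-(trimethylsilyl)phenyl trifluoromethanesulfonate (ring-pair aryne precursor B–C) | FC(F)(F)S(=O)(=O)Oc1cc(OCc7ccccc7)c(Oc2cc(OCc7ccccc7)c(OCc7ccccc7)c(OCc7ccccc7)c2OCOC)c(OCc7ccccc7)c1[Si](C)(C)C | intermediate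
20 | 3,5-bis(benzyloxy)-4-[3,4,5-tris(benzyloxy)-2-(methoxymethoxy)phenoxy]benzyne (aryne of 19; triple bond C-1≡C-2 of ring B) | C1#CC(OCc7ccccc7)=C(Oc2cc(OCc7ccccc7)c(OCc7ccccc7)c(OCc7ccccc7)c2OCOC)C(OCc7ccccc7)=C1 | intermediate
21 | three-ring MOM ether A–C (8 OBn; OMOM on C-6 of ring C) | c7ccccc7COc1cc(OCc7ccccc7)c(Oc2cc(OCc7ccccc7)c(Oc3cc(OCc7ccccc7)c(OCc7ccccc7)c(OCc7ccccc7)c3OCOC)c(OCc7ccccc7)c2)c(OCc7ccccc7)c1 | intermediate
22 | three-ring phenol A–C: 2,3,4-tris(benzyloxy)-6-{2,6-bis(benzyloxy)-4-[2,4,6-tris(benzyloxy)phenoxy]phenoxy}phenol | c7ccccc7COc1cc(OCc7ccccc7)c(Oc2cc(OCc7ccccc7)c(Oc3cc(OCc7ccccc7)c(OCc7ccccc7)c(OCc7ccccc7)c3O)c(OCc7ccccc7)c2)c(OCc7ccccc7)c1 | intermediate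
23 | five-ring MOM ether A–E (13 OBn; OMOM on C-6 of ring E) | c7ccccc7COc1cc(OCc7ccccc7)c(Oc2cc(OCc7ccccc7)c(Oc3cc(OCc7ccccc7)c(OCc7ccccc7)c(OCc7ccccc7)c3Oc3cc(OCc7ccccc7)c(Oc4cc(OCc7ccccc7)c(OCc7ccccc7)c(OCc7ccccc7)c4OCOC)c(OCc7ccccc7)c3)c(OCc7ccccc7)c2)c(OCc7ccccc7)c1 | intermediate
24 | five-ring phenol A–E (13 OBn; OH on C-6 of ring E) | c7ccccc7COc1cc(OCc7ccccc7)c(Oc2cc(OCc7ccccc7)c(Oc3cc(OCc7ccccc7)c(OCc7ccccc7)c(OCc7ccccc7)c3Oc3cc(OCc7ccccc7)c(Oc4cc(OCc7ccccc7)c(OCc7ccccc7)c(OCc7ccccc7)c4O)c(OCc7ccccc7)c3)c(OCc7ccccc7)c2)c(OCc7ccccc7)c1 | intermediate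
25 | seven-ring MOM ether A–G (18 OBn; OMOM on C-6 of ring G) | c7ccccc7COc1cc(OCc7ccccc7)c(Oc2cc(OCc7ccccc7)c(Oc3cc(OCc7ccccc7)c(OCc7ccccc7)c(OCc7ccccc7)c3Oc3cc(OCc7ccccc7)c(Oc4cc(OCc7ccccc7)c(OCc7ccccc7)c(OCc7ccccc7)c4Oc4cc(OCc7ccccc7)c(Oc5cc(OCc7ccccc7)c(OCc7ccccc7)c(OCc7ccccc7)c5OCOC)c(OCc7ccccc7)c4)c(OCc7ccccc7)c3)c(OCc7ccccc7)c2)c(OCc7ccccc7)c1 | intermediate
26 | seven-ring phenol A–G (18 OBn; OH on C-6 of ring G) | c7ccccc7COc1cc(OCc7ccccc7)c(Oc2cc(OCc7ccccc7)c(Oc3cc(OCc7ccccc7)c(OCc7ccccc7)c(OCc7ccccc7)c3Oc3cc(OCc7ccccc7)c(Oc4cc(OCc7ccccc7)c(OCc7ccccc7)c(OCc7ccccc7)c4Oc4cc(OCc7ccccc7)c(Oc5cc(OCc7ccccc7)c(OCc7ccccc7)c(OCc7ccccc7)c5O)c(OCc7ccccc7)c4)c(OCc7ccccc7)c3)c(OCc7ccccc7)c2)c(OCc7ccccc7)c1 | intermediate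
27 | nine-ring MOM ether A–I (23 OBn; OMOM on C-6 of ring I) | c7ccccc7COc1cc(OCc7ccccc7)c(Oc2cc(OCc7ccccc7)c(Oc3cc(OCc7ccccc7)c(OCc7ccccc7)c(OCc7ccccc7)c3Oc3cc(OCc7ccccc7)c(Oc4cc(OCc7ccccc7)c(OCc7ccccc7)c(OCc7ccccc7)c4Oc4cc(OCc7ccccc7)c(Oc5cc(OCc7ccccc7)c(OCc7ccccc7)c(OCc7ccccc7)c5Oc5cc(OCc7ccccc7)c(Oc6cc(OCc7ccccc7)c(OCc7ccccc7)c(OCc7ccccc7)c6OCOC)c(OCc7ccccc7)c5)c(OCc7ccccc7)c4)c(OCc7ccccc7)c3)c(OCc7ccccc7)c2)c(OCc7ccccc7)c1 | intermediate
28 | nine-ring phenol A–I (23 OBn; OH on C-6 of ring I) | c7ccccc7COc1cc(OCc7ccccc7)c(Oc2cc(OCc7ccccc7)c(Oc3cc(OCc7ccccc7)c(OCc7ccccc7)c(OCc7ccccc7)c3Oc3cc(OCc7ccccc7)c(Oc4cc(OCc7ccccc7)c(OCc7ccccc7)c(OCc7ccccc7)c4Oc4cc(OCc7ccccc7)c(Oc5cc(OCc7ccccc7)c(OCc7ccccc7)c(OCc7ccccc7)c5Oc5cc(OCc7ccccc7)c(Oc6cc(OCc7ccccc7)c(OCc7ccccc7)c(OCc7ccccc7)c6O)c(OCc7ccccc7)c5)c(OCc7ccccc7)c4)c(OCc7ccccc7)c3)c(OCc7ccccc7)c2)c(OCc7ccccc7)c1 | intermediate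
29 | ten-ring hexacosa-O-benzyl ether A–J (all 26 oxygens as OBn) | c7ccccc7COc1cc(OCc7ccccc7)c(Oc2cc(OCc7ccccc7)c(Oc3cc(OCc7ccccc7)c(OCc7ccccc7)c(OCc7ccccc7)c3Oc3cc(OCc7ccccc7)c(Oc4cc(OCc7ccccc7)c(OCc7ccccc7)c(OCc7ccccc7)c4Oc4cc(OCc7ccccc7)c(Oc5cc(OCc7ccccc7)c(OCc7ccccc7)c(OCc7ccccc7)c5Oc5cc(OCc7ccccc7)c(Oc6cc(OCc7ccccc7)c(OCc7ccccc7)c(OCc7ccccc7)c6Oc6cc(OCc7ccccc7)c(OCc7ccccc7)c(OCc7ccccc7)c6)c(OCc7ccccc7)c5)c(OCc7ccccc7)c4)c(OCc7ccccc7)c3)c(OCc7ccccc7)c2)c(OCc7ccccc7)c1 | intermediate
30 | CNP0255890.0 (ten-ring chain A–J, all 26 oxygens as OH; achiral) | Oc1cc(O)c(Oc2cc(O)c(Oc3cc(O)c(O)c(O)c3Oc3cc(O)c(Oc4cc(O)c(O)c(O)c4Oc4cc(O)c(Oc5cc(O)c(O)c(O)c5Oc5cc(O)c(Oc6cc(O)c(O)c(O)c6Oc6cc(O)c(O)c(O)c6)c(O)c5)c(O)c4)c(O)c3)c(O)c2)c(O)c1 | target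

**Step count and risks**

Total step count: 15. Longest linear sequence: 13 steps (5 → 6 → 8 → 12 → 13 → 14 → 18 → 19 → 22 → 24 → 26 → 28 → 29 → 30).

Steps most likely to fail:

1. Step 8 (proposed new method). The magnesium phenoxide of 12 may add too slowly, so that aryne 15 is lost to self-reaction or to the Grignard reagent before the ether forms. Fallback with known chemistry: ring C would be brought in with its oxygen already in place and joined by a room-temperature Chan–Lam coupling, which leaves the silyl triflate of 12 untouched. Commercial 2,3,4-trihydroxybenzaldehyde would be benzylated (BnBr, K2CO3, DMF) to 2,3,4-tris(benzyloxy)benzaldehyde F1 as the first new compound. Baeyer–Villiger oxidation of F1 (3-chloroperoxybenzoic acid, CH2Cl2) and formate methanolysis would give 2,3,4-tris(benzyloxy)phenol F2 in one operation. NIS would iodinate F2 ortho to the hydroxyl and give 6-iodo-2,3,4-tris(benzyloxy)phenol F3 as the only ortho product, and MOMCl would protect F3 as 1-iodo-2-(methoxymethoxy)-3,4,5-tris(benzyloxy)benzene F4 before metalation. Iodine–magnesium exchange on F4 (iPrMgCl, THF, −20 °C), B(OMe)3 and hydrolysis would give [3,4,5-tris(benzyloxy)-2-(methoxymethoxy)phenyl]boronic acid F5 for the coupling. Cu(OAc)2, pyridine, 4 Å molecular sieves and air in CH2Cl2 at rt would then couple F5 with the phenol 12 and give 19. The fallback sets out from 12 and comes back to the route at 19.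

2. Step 13. With the large, hindered phenoxide of 26 the bimolecular addition may become slower than consumption of aryne 20 by fluoride and traces of water, so that conversion stalls. Fallback: the same bond would be made by palladium-catalysed C–O coupling of a silicon-free triflate. Compound 18 would be protodesilylated (CF3CO2H, CH2Cl2, 0 °C) to 3,5-bis(benzyloxy)-4-[3,4,5-tris(benzyloxy)-2-hydroxyphenoxy]phenyl trifluoromethanesulfonate F6 as a silicon-free phenol, and MOMCl would protect F6 as 3,5-bis(benzyloxy)-4-[3,4,5-tris(benzyloxy)-2-(methoxymethoxy)phenoxy]phenyl trifluoromethanesulfonate F7 for the coupling. F7 would be coupled with 26 using Pd(OAc)2, 2-(di-tert-butylphosphino)-2',4',6'-triisopropylbiphenyl and K3PO4 in toluene at 100 °C; zerovalent palladium inserts into the unhindered C-1–OTf bond. The fallback sets out from 18 and comes back to the route at 27, which is then unmasked with acid as in step 13.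

3. Step 15. Hydrogenolysis may stop short as the substrate turns from lipophilic to highly polar and binds to the catalyst, and the free polyphenol may oxidise in air during isolation. Fallback: the benzyl ethers would be cleaved by a Lewis-acid pathway (BCl3, pentamethylbenzene as cation scavenger, CH2Cl2, −78 °C). The crude polyphenol would be acetylated at once (Ac2O, pyridine) to the hexacosaacetate of the target F8 and purified on silica as this ester. Methanolysis of F8 under argon (K2CO3 cat., MeOH, 0 °C, then acidification) would release the target. The fallback sets out from 29 and comes back to the route at 30.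

Further compounds
F1 | step 8 | 2,3,4-tris(benzyloxy)benzaldehyde | O=Cc1ccc(OCc2ccccc2)c(OCc2ccccc2)c1OCc1ccccc1
F2 | step 8 | 2,3,4-tris(benzyloxy)phenol | Oc1ccc(OCc2ccccc2)c(OCc2ccccc2)c1OCc1ccccc1
F3 | step 8 | 6-iodo-2,3,4-tris(benzyloxy)phenol | Oc1c(I)cc(OCc2ccccc2)c(OCc2ccccc2)c1OCc1ccccc1
F4 | step 8 | 1-iodo-2-(methoxymethoxy)-3,4,5-tris(benzyloxy)benzene | COCOc1c(I)cc(OCc2ccccc2)c(OCc2ccccc2)c1OCc1ccccc1
F5 | step 8 | [3,4,5-tris(benzyloxy)-2-(methoxymethoxy)phenyl]boronic acid | COCOc1c(B(O)O)cc(OCc2ccccc2)c(OCc2ccccc2)c1OCc1ccccc1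
F6 | step 13 | 3,5-bis(benzyloxy)-4-[3,4,5-tris(benzyloxy)-2-hydroxyphenoxy]phenyl trifluoromethanesulfonate | FC(F)(F)S(=O)(=O)Oc1cc(OCc7ccccc7)c(Oc2cc(OCc7ccccc7)c(OCc7ccccc7)c(OCc7ccccc7)c2O)c(OCc7ccccc7)c1
F7 | step 13 | 3,5-bis(benzyloxy)-4-[3,4,5-tris(benzyloxy)-2-(methoxymethoxy)phenoxy]phenyl trifluoromethanesulfonate | FC(F)(F)S(=O)(=O)Oc1cc(OCc7ccccc7)c(Oc2cc(OCc7ccccc7)c(OCc7ccccc7)c(OCc7ccccc7)c2OCOC)c(OCc7ccccc7)c1
F8 | step 15 | hexacosaacetate of the target | CC(=O)Oc1cc(OC(C)=O)c(Oc2cc(OC(C)=O)c(Oc3cc(OC(C)=O)c(OC(C)=O)c(OC(C)=O)c3Oc3cc(OC(C)=O)c(Oc4cc(OC(C)=O)c(OC(C)=O)c(OC(C)=O)c4Oc4cc(OC(C)=O)c(Oc5cc(OC(C)=O)c(OC(C)=O)c(OC(C)=O)c5Oc5cc(OC(C)=O)c(Oc6cc(OC(C)=O)c(OC(C)=O)c(OC(C)=O)c6Oc6cc(OC(C)=O)c(OC(C)=O)c(OC(C)=O)c6)c(OC(C)=O)c5)c(OC(C)=O)c4)c(OC(C)=O)c3)c(OC(C)=O)c2)c(OC(C)=O)c1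
A1 | direct plan | 4-(6-iodo-2,3,4-trimethoxyphenoxy)-2,6-dimethoxybenzaldehyde | COc1cc(Oc2c(I)cc(OC)c(OC)c2OC)cc(OC)c1C=O
A2 | direct plan | 2,6-dimethoxy-4-(2,4,6-trimethoxyphenoxy)phenol | COc1cc(OC)c(Oc2cc(OC)c(O)c(OC)c2)c(OC)c1
A3 | direct plan | pentacosa-O-methyl ether of the target (free OH on C-4 of ring J) | COc1cc(OC)c(Oc2cc(OC)c(Oc3cc(OC)c(OC)c(OC)c3Oc3cc(OC)c(Oc4cc(OC)c(OC)c(OC)c4Oc4cc(OC)c(Oc5cc(OC)c(OC)c(OC)c5Oc5cc(OC)c(Oc6cc(OC)c(OC)c(OC)c6Oc6cc(OC)c(O)c(OC)c6)c(OC)c5)c(OC)c4)c(OC)c3)c(OC)c2)c(OC)c1
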